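**Retrosynthetic overview**
- Haterumaimide J ⇐ succinimide closure by ammonolysis of a trans γ-lactone methyl ester (also frees the C12 and C18 hydroxyls) ⇐ C8 methylenation ⇐ C2–H chlorination of a keto lactone.
- Keto lactone ⇐ C11–C12 bond by visible-light decarboxylative radical conjugate addition of a malate-derived lactone acid to a 9-methylene-8-decalone (sets C12 and C9).
- Methylene decalone ⇐ levopimaric acid with ring C cut away (diene cleavage, then dehydrodecarboxylation); rings A and B with C4, C5, C10 and the C18 oxygen are bought.
- Lactone acid ⇐ dimethyl (S)-malate + tert-butyl bromoacetate (Fráter–Seebach alkylation sets C13; the malate carbinol centre is later spent as the radical site).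
- Ring order: decalin bought; temporary γ-lactone closed before the coupling; succinimide ring closed last.

Assumption: levopimaric acid (main resin acid of pine oleoresin) is taken as a purchasable chiral-pool acid. Atom labels C1–C20 follow labdane numbering of the target.

**Route**

Step 1
Reactants: 1 levopimaric acid
Product: 3 levopimaryl acetate, via levopimarol 2 (not isolated)
Conditions: LiAlH4, THF, 0 °C → reflux; then Ac2O, pyridine, DMAP (cat.), CH2Cl2, rt
Reagents that add atoms: acetic anhydride CC(=O)OC(C)=O
Why: LiAlH4 reduces the hindered C18 acid without touching the diene or any stereocentre (hydride reduction), and the crude neopentyl alcohol is acetylated at once (DMAP-catalysed acylation) so the acid-labile diene alcohol is never stored.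

Step 2
Reactants: 3 levopimaryl acetate
Product: 4 keto acid
Conditions: RuCl3·xH2O (5 mol%), NaIO4 (7 equiv), EtOAc/MeCN/H2O, 0 °C → rt
Reagents that add atoms: sodium periodate [Na+].[O-]I(=O)(=O)=O; water O
Why: Ruthenium tetroxide formed in the flask cleaves both trisubstituted alkenes of the ring C diene (oxidative alkene cleavage), leaving the C8 ketone and the C12 acid and excising C13–C14 with the isopropyl group, while C9 keeps its stable equatorial configuration.

Step 3
Reactants: 4 keto acid
Product: 5 methylene decalone
Conditions: 9-mesitylacridine (10 mol%), Co(dmgH)2(py)Cl (5 mol%), CH2Cl2, 400 nm LEDs, rt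
Reagents that add atoms: none
Why: Photoinduced proton-coupled electron transfer in the acridine–acid complex gives CO2 and the primary C11 radical, and the cobalt complex removes the weak C9–H next to the ketone to release the enone and H2 (photocatalytic dehydrodecarboxylation, the catalytic counterpart of the Kochi oxidative decarboxylation).

Step 4
Reactants: 6 dimethyl (S)-malate; 7 tert-butyl bromoacetate
Product: 8 hydroxy triester
Conditions: LiN(SiMe3)2 (2.2 equiv), THF, −78 °C; then 7, −78 → −20 °C; AcOH
Reagents that add atoms: none
Why: Fráter–Seebach alkylation: the chelated lithium alkoxide–enolate is alkylated anti to the alkoxide, so the bought (S) carbinol sets the new centre (future C13) as (R); the minor syn isomer (about 1 part in 10) is removed by chromatography.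

Step 5
Reactants: 8 hydroxy triester
Product: 10 cis lactone acid, via hydroxy acid 9 (not isolated)
Conditions: LiOH (1.05 equiv), THF/H2O, 0 °C; 1 M HCl; then TFA/CH2Cl2 (1:4), rt
Reagents that add atoms: lithium hydroxide [Li+].[OH-]
Why: The α-hydroxy methyl ester is the most electrophilic ester and is saponified selectively, then acid removes the tert-butyl group and the freed acid closes the γ-lactone on the carbinol oxygen with both centres untouched (selective saponification, then acid-catalysed lactonisation).

Step 6
Reactants: 5 methylene decalone; 10 cis lactone acid (1.5 equiv)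
Product: 11 keto lactone
Conditions: Ir[dF(CF3)ppy]2(dtbbpy)PF6 (2 mol%), K2HPO4 (1.2 equiv), DMF, 450 nm LEDs, rt
Reagents that add atoms: none
Why: Proposed new method: the excited photocatalyst oxidises the carboxylate of 10 and loss of CO2 gives a planar α-acyloxy radical at C12 inside the lactone, whose neighbouring C13 ester shields one face, so the radical adds to the unhindered methylene terminus of 5 anti to that ester (trans lactone = 12S beside 13R; the cis acid is inverted at C12), and the resulting α-keto radical is reduced to the enolate and protonated from the α face opposite the axial C10 methyl to give the equatorial 9β side chain (also the thermodynamic epimer); the closest known reaction is the photoredox decarboxylative Giese addition of α-amino and α-alkoxy acids to Michael acceptors, here extended to a lactone acid with a vicinal ester as the only control element and to a hindered 2-methylene-1-decalone, a pairing for which I know of no precedent.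

Step 7
Reactants: 11 keto lactone
Product: 12 chloro keto lactone
Conditions: N-chloro-N-tert-butyl-3,5-bis(trifluoromethyl)benzamide (1.2 equiv), Cs2CO3 (1 equiv), PhH, 55 °C, visible light
Reagents that add atoms: N-chloro-N-tert-butyl-3,5-bis(trifluoromethyl)benzamide CC(C)(C)N(Cl)C(=O)c1cc(cc(c1)C(F)(F)F)C(F)(F)F
Why: The bulky amidyl radical abstracts hydrogen from the most electron-rich, least hindered methylene, C2 of ring A (ring B and the side chain are deactivated by ketone, lactone and esters; C1 and C3 are shielded by their quaternary neighbours, C3 also by the acetoxymethyl group), and chlorine is delivered to the equatorial α face away from the two axial methyls (N-chloroamide radical-chain C–H chlorination, as established on sclareolide).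

Step 8
Reactants: 12 chloro keto lactone
Product: 13 chloro methylene lactone
Conditions: Zn, CH2Br2, TiCl4, THF/CH2Cl2, 0 °C → rt
Reagents that add atoms: dibromomethane BrCBr
Why: Takai–Lombardo methylenation: the non-basic dizinc/titanium methylene reagent converts the hindered C8 ketone into the exocyclic alkene without enolising C9 or C13 and leaves lactone, esters and chloride alone.

Step 9
Reactants: 13 chloro methylene lactone
Product: 15 haterumaimide J, via hydroxy amide ester 14 (not isolated)
Conditions: NH3 (7 M in MeOH), rt; then NaOMe (2 equiv), 0 °C; AcOH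
Reagents that add atoms: ammonia N
Why: Ammonia opens the lactone to the primary amide (freeing the C12 hydroxyl) and removes the acetate, and methoxide then drives 5-exo attack of the amide nitrogen on the C16 methyl ester to the acidic imide, whose sodium salt is the thermodynamic sink (ammonolysis, then base-mediated imide formation; no stereocentre is touched).

**Compound list**

1 | levopimaric acid, abieta-8(14),12-dien-18-oic acid (5α-H, 9α-H, 10β-CH3, 4β-CH3, 4α-CO2H) | C1=C2CC[C@H]3[C@](C)(C(=O)O)CCC[C@]3(C)[C@H]2CC=C1C(C)C | starting material
2 | levopimarol, abieta-8(14),12-dien-18-ol (same ring stereochemistry) | C1=C2CC[C@H]3[C@](C)(CO)CCC[C@]3(C)[C@H]2CC=C1C(C)C | intermediate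
3 | levopimaryl acetate, 18-acetoxyabieta-8(14),12-diene | C1=C2CC[C@H]3[C@](C)(COC(C)=O)CCC[C@]3(C)[C@H]2CC=C1C(C)C | intermediate
4 | keto acid, 18-acetoxy-8-oxo-13,14,15,16,17-pentanorlabdan-12-oic acid (trans-decalin; 5α-H, 9α-H, 10β-CH3, 4β-CH3, 4α-CH2OAc) | O=C1CC[C@H]2[C@](C)(COC(C)=O)CCC[C@]2(C)[C@H]1CC(=O)O | intermediate
5 | methylene decalone, 18-acetoxy-12,13,14,15,16,17-hexanorlabd-9(11)-en-8-one (5α-H, 10β-CH3, 4β-CH3, 4α-CH2OAc) | C=C1C(=O)CC[C@H]2[C@](C)(COC(C)=O)CCC[C@]12C | intermediate
6 | dimethyl (S)-malate | COC(=O)C[C@H](O)C(=O)OC | starting material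
7 | tert-butyl bromoacetate | CC(C)(C)OC(=O)CBr | starting material
8 | hydroxy triester, 1-tert-butyl 2,3-dimethyl (2R,3S)-3-hydroxypropane-1,2,3-tricarboxylate | COC(=O)[C@@H](O)[C@@H](CC(=O)OC(C)(C)C)C(=O)OC | intermediate
9 | hydroxy acid, (2S,3R)-5-tert-butoxy-2-hydroxy-3-(methoxycarbonyl)-5-oxopentanoic acid | OC(=O)[C@@H](O)[C@@H](CC(=O)OC(C)(C)C)C(=O)OC | intermediate
10 | cis lactone acid, (2S,3R)-3-(methoxycarbonyl)-5-oxotetrahydrofuran-2-carboxylic acid | OC(=O)[C@H]1OC(=O)C[C@H]1C(=O)OC | intermediate
11 | keto lactone, methyl (12S,13R)-18-acetoxy-8-oxo-17-norlabdan-15,12-olid-16-oate (trans-2,3-disubstituted γ-lactone on the 9β-CH2 arm) | O=C1CC[C@H]2[C@](C)(COC(C)=O)CCC[C@]2(C)[C@H]1C[C@@H]1OC(=O)C[C@H]1C(=O)OC | intermediate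
12 | chloro keto lactone, 2α-chloro (equatorial) derivative of 11 | O=C1CC[C@H]2[C@](C)(COC(C)=O)C[C@H](Cl)C[C@]2(C)[C@H]1C[C@@H]1OC(=O)C[C@H]1C(=O)OC | intermediate
13 | chloro methylene lactone, methyl (12S,13R)-18-acetoxy-2α-chlorolabd-8(17)-en-15,12-olid-16-oate | C=C1CC[C@H]2[C@](C)(COC(C)=O)C[C@H](Cl)C[C@]2(C)[C@H]1C[C@@H]1OC(=O)C[C@H]1C(=O)OC | intermediate
14 | hydroxy amide ester, methyl (12S,13R)-15-amino-2α-chloro-12,18-dihydroxy-15-oxolabd-8(17)-en-16-oate | C=C1CC[C@H]2[C@](C)(CO)C[C@H](Cl)C[C@]2(C)[C@H]1C[C@H](O)[C@@H](CC(N)=O)C(=O)OC | intermediate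
15 | haterumaimide J (2α-Cl, 4α-CH2OH, 12S-OH, 13R succinimide) | C=C1CC[C@H]2[C@](C)(CO)C[C@H](Cl)C[C@]2(C)[C@H]1C[C@H](O)[C@H]1CC(=O)NC1=O | target

**Step count and risks**

Total: 9 steps. Longest linear sequence: 7 steps (steps 1, 2, 3, 6, 7, 8, 9 from levopimaric acid).

Stereocentres: C4, C5 and C10 are bought in 1. C9 is reset in step 6 under control of C10. C2 is set in step 7 by the ring conformation. C13 is set in step 4 by the malate centre, and C12 in step 6 by C13.

Most likely to fail:

1. Step 6 (proposed new method). Risks are slow oxidation of the electron-poor α-acyloxy carboxylate, modest trans selectivity at C12, and oligomerisation of enone 5. The fallback uses known chemistry and sets out from keto acid 4 and lactone acid 10, bypassing enone 5. Both acids are turned into redox-active esters with N-hydroxyphthalimide, DIC and DMAP: the N-(acyloxy)phthalimide of the keto acid F1 and the N-(acyloxy)phthalimide of the lactone acid F2. These are joined by nickel-electrocatalytic doubly decarboxylative C(sp3)–C(sp3) cross-coupling (NiCl2·6H2O, terpyridine ligand, AgNO3, Mg anode, carbon cathode, NMP, constant current). The lactone radical is again captured anti to the ester, and the route is rejoined at keto lactone 11.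

2. Step 7. Risks are imperfect site selectivity on an advanced intermediate and base-induced β-elimination of the lactone. The fallback moves the chlorination to the simple bicyclic stage and sets out from keto acid 4. The acid is masked with Boc2O, DMAP and t-BuOH as the tert-butyl ester of the keto acid F3. This is chlorinated with the same N-chloroamide under light to the 2α-chloro tert-butyl ester F4. TFA then frees the 2α-chloro keto acid F5, and the conditions of step 3 give the 2α-chloro methylene decalone F6. Coupling with 10 under the conditions of step 6 rejoins the route at chloro keto lactone 12.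

3. Step 9. Risks are over-ammonolysis to the diamide, retro-aldol or elimination at the β-hydroxy ester stage, and partition between lactone amide and hydroxy imide. The fallback is stepwise and sets out from 13. LiOH in THF/H2O followed by acidification cleaves the acetate and the methyl ester and re-closes the lactone, giving the lactone acid with free C18 alcohol F7. Coupling with NH4Cl (EDC·HCl, HOBt, i-Pr2NEt, DMF) gives the lactone primary carboxamide F8. KOt-Bu in THF at −20 °C then moves the acyl group from oxygen to the amide nitrogen, and an AcOH quench delivers the route back at target 15.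

**Further compounds**

F1 | step 6 | 1,3-dioxoisoindolin-2-yl ester of keto acid 4 | O=C1CC[C@H]2[C@](C)(COC(C)=O)CCC[C@]2(C)[C@H]1CC(=O)ON1C(=O)c2ccccc2C1=O
F2 | step 6 | 2-(1,3-dioxoisoindolin-2-yl) 3-methyl (2S,3R)-5-oxotetrahydrofuran-2,3-dicarboxylate | O=C(ON1C(=O)c2ccccc2C1=O)[C@H]1OC(=O)C[C@H]1C(=O)OC
F3 | step 7 | tert-butyl ester of keto acid 4 | O=C1CC[C@H]2[C@](C)(COC(C)=O)CCC[C@]2(C)[C@H]1CC(=O)OC(C)(C)C
F4 | step 7 | 2α-chloro tert-butyl ester | O=C1CC[C@H]2[C@](C)(COC(C)=O)C[C@H](Cl)C[C@]2(C)[C@H]1CC(=O)OC(C)(C)C
F5 | step 7 | 2α-chloro keto acid | O=C1CC[C@H]2[C@](C)(COC(C)=O)C[C@H](Cl)C[C@]2(C)[C@H]1CC(=O)O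
F6 | step 7 | 2α-chloro methylene decalone | C=C1C(=O)CC[C@H]2[C@](C)(COC(C)=O)C[C@H](Cl)C[C@]12C
F7 | step 9 | (12S,13R)-2α-chloro-18-hydroxylabd-8(17)-en-15,12-olid-16-oic acid | C=C1CC[C@H]2[C@](C)(CO)C[C@H](Cl)C[C@]2(C)[C@H]1C[C@@H]1OC(=O)C[C@H]1C(=O)O
F8 | step 9 | (12S,13R)-2α-chloro-18-hydroxylabd-8(17)-en-15,12-olide-16-carboxamide | C=C1CC[C@H]2[C@](C)(CO)C[C@H](Cl)C[C@]2(C)[C@H]1C[C@@H]1OC(=O)C[C@H]1C(N)=O
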